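**Strategy.** Derrisdione A is cut at two neighbouring bonds of the benzene ring of its 2H-chromene: C7–O and C6–C(=O). The C7 hydroxyl and the C6 acyl carbon are ortho to each other, and C6 also lies next to the C5 methoxyl. An aryne flanked by a methoxyl gives exactly this arrangement once a carboxylate has attacked its remote carbon and passed its acyl group to the adjacent carbanion. One operation therefore attaches the whole masked aryl-diketone arm and sets the phenol free. The aryne precursor is a fully substituted chromene with a C6 trimethylsilyl and a C7 triflate group. Its partner is 4-hydroxyphenylglyoxylic acid with the ketone as a dimethyl ketal and the phenol as a fluoride-stable methoxymethyl ether.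

Key step: step 10

Remark on the chemistry: 2H-chromene numbering (O1, C2, C3, C4, C4a, C5 to C8, C8a) is used for all bicyclic compounds; the phenol of the arylglyoxylic partner is carried as a methoxymethyl (MOM) ether because a phenolic silyl ether would be cleaved by the fluoride that releases the aryne and the freed phenoxide would add to the aryne, and the acid is turned into its dry cesium salt before the aryne is generated so that no acidic proton is present.

**Route**

Step 1
Reactants: 1 5-methoxyresorcinol
Product: 2 1-methoxy-3,5-bis(methoxymethoxy)benzene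
Conditions: MOMCl, iPr2NEt, CH2Cl2, 0 °C to rt
Reagents that add atoms: chloromethyl methyl ether, COCCl
Why: Williamson-type O-alkylation of both phenols should be clean, and the two MOM ethers then act as the directing groups for the metalation in step 2.

Step 2
Reactants: 2 1-methoxy-3,5-bis(methoxymethoxy)benzene; 3 prenyl bromide (1-bromo-3-methylbut-2-ene)
Product: 5 5-methoxy-1,3-bis(methoxymethoxy)-2-(3-methylbut-2-en-1-yl)benzene, via aryllithium 4 (not isolated)
Conditions: n-BuLi, TMEDA, THF, 0 °C; then 3, −78 °C to rt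
Reagents that add atoms: none
Why: Directed ortho-metalation should take place at the ring carbon flanked by the two MOM ethers, the best-chelated and most acidic position, and SN2 alkylation of the aryllithium by the primary allylic bromide gives a mirror-symmetric arene whose two open ring positions are equivalent.

Step 3
Reactants: 5 5-methoxy-1,3-bis(methoxymethoxy)-2-(3-methylbut-2-en-1-yl)benzene
Product: 6 2-bromo-1-methoxy-3,5-bis(methoxymethoxy)-4-(3-methylbut-2-en-1-yl)benzene
Conditions: NBS (1.0 equiv), MeCN, −30 °C to 0 °C, dark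
Reagents that add atoms: N-bromosuccinimide, O=C1CCC(=O)N1Br
Why: Electrophilic aromatic bromination should be much faster on the trioxygenated ring than on the trisubstituted alkene, the two open positions are equivalent, the first bromine deactivates the ring against a second, and no free phenol is present that could close onto a bromonium ion.

Step 4
Reactants: 6 2-bromo-1-methoxy-3,5-bis(methoxymethoxy)-4-(3-methylbut-2-en-1-yl)benzene
Product: 7 4-bromo-5-methoxy-2-(3-methylbut-2-en-1-yl)benzene-1,3-diol
Conditions: HCl (1.25 M in MeOH), 40 °C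
Reagents that add atoms: none
Why: Acid-catalysed transacetalisation in methanol removes both MOM groups as dimethoxymethane under dilute conditions of the kind routinely tolerated by aryl prenyl groups and aryl bromides.

Step 5
Reactants: 7 4-bromo-5-methoxy-2-(3-methylbut-2-en-1-yl)benzene-1,3-diol; 8 3-methylbut-2-enal
Product: 10 6-bromo-5-methoxy-2,2-dimethyl-8-(3-methylbut-2-en-1-yl)-2H-chromen-7-ol, via ortho-quinone methide 9 (not isolated)
Conditions: ethylenediammonium diacetate (20 mol %), PhMe, 110 °C
Reagents that add atoms: none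
Why: Amine-salt-catalysed Knoevenagel-type condensation of the enal at the only free ring carbon gives a vinyl ortho-quinone methide that closes by oxa-6π electrocyclisation onto the adjacent oxygen (a formal [3+3] chromene annulation), and because bromine occupies the position next to the other hydroxyl only one chromene can form, with the free hydroxyl at C7.

Step 6
Reactants: 10 6-bromo-5-methoxy-2,2-dimethyl-8-(3-methylbut-2-en-1-yl)-2H-chromen-7-ol
Product: 14 5-methoxy-2,2-dimethyl-8-(3-methylbut-2-en-1-yl)-6-(trimethylsilyl)-2H-chromen-7-yl trifluoromethanesulfonate, via silyl ether 11 (not isolated), via aryllithium 12 (not isolated), via lithium phenoxide 13 (not isolated)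
Conditions: HMDS (neat), 80 °C, then evaporation; n-BuLi, THF, −78 °C; Tf2O, −78 °C to 0 °C; chromatography on Et3N-buffered silica
Reagents that add atoms: hexamethyldisilazane, C[Si](C)(C)N[Si](C)(C)C; trifluoromethanesulfonic anhydride, O=S(=O)(OS(=O)(=O)C(F)(F)F)C(F)(F)F
Why: O-silylation, bromine–lithium exchange and retro-Brook (1,3 oxygen-to-carbon) silyl migration place the silane on C6 and leave the C7 lithium phenoxide, which is trapped as the triflate; this is the standard one-pot conversion of ortho-bromophenols into ortho-silylaryl triflates, and the exchange at −78 °C outruns any deprotonation.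

Step 7
Reactants: 15 4-hydroxyphenylglyoxylic acid
Product: 16 methyl 2-(4-hydroxyphenyl)-2,2-dimethoxyacetate
Conditions: HC(OMe)3, MeOH, H2SO4 (cat.), 65 °C
Reagents that add atoms: trimethyl orthoformate, COC(OC)OC; methanol, CO
Why: Fischer esterification and acid-catalysed ketalisation of the activated α-keto group proceed together, with the orthoformate consuming the water that forms.

Step 8
Reactants: 16 methyl 2-(4-hydroxyphenyl)-2,2-dimethoxyacetate
Product: 17 methyl 2,2-dimethoxy-2-[4-(methoxymethoxy)phenyl]acetate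
Conditions: MOMCl, iPr2NEt, CH2Cl2, 0 °C to rt
Reagents that add atoms: chloromethyl methyl ether, COCCl
Why: Williamson-type O-alkylation under basic conditions leaves the ketal untouched and installs a phenol protecting group that is inert to fluoride, carbanions and hydroxide.

Step 9
Reactants: 17 methyl 2,2-dimethoxy-2-[4-(methoxymethoxy)phenyl]acetate
Product: 19 2,2-dimethoxy-2-[4-(methoxymethoxy)phenyl]acetic acid, via sodium carboxylate 18 (not isolated)
Conditions: NaOH, MeOH/H2O, 50 °C; then cold 1 M HCl to pH 3, immediate extraction (EtOAc, 0 °C)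
Reagents that add atoms: sodium hydroxide, [Na+].[OH-]
Why: Saponification (BAc2 hydrolysis) of the inductively activated methyl ester spares the ketal and the MOM ether, and brief cold acidification should free the acid without ketal hydrolysis.

Step 10
Reactants: 14 5-methoxy-2,2-dimethyl-8-(3-methylbut-2-en-1-yl)-6-(trimethylsilyl)-2H-chromen-7-yl trifluoromethanesulfonate; 19 2,2-dimethoxy-2-[4-(methoxymethoxy)phenyl]acetic acid
Product: 24 1-[7-hydroxy-5-methoxy-2,2-dimethyl-8-(3-methylbut-2-en-1-yl)-2H-chromen-6-yl]-2,2-dimethoxy-2-[4-(methoxymethoxy)phenyl]ethan-1-one, via cesium carboxylate 20 (not isolated), via aryne 21 (not isolated), via aryl anion 22 (not isolated), via cesium phenoxide 23 (not isolated)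
Conditions: 19 (1.5 equiv), Cs2CO3 (0.75 equiv), MeOH, rt, then evaporation and PhMe azeotrope; CsF (3 equiv), 18-crown-6 (0.3 equiv), THF, 50 °C, slow addition of 14 (1.0 equiv); then aq. NH4Cl
Reagents that add atoms: none
Why: Proposed new method: fluoride attacks silicon and expels triflate to give the C6–C7 aryne, the cesium carboxylate adds through oxygen at C7, and the C6 aryl anion attacks the ester carbonyl through a four-membered transition structure whose collapse moves the acyl group to C6 and leaves the C7 phenoxide, so the C7–O bond and the C6–C(acyl) bond form in one flask. The closest known reaction type is the insertion of simple arynes into the C–O bond of carboxylic acids to give ortho-hydroxyaryl ketones, in essence an aryne-triggered anionic ortho-Fries shift, which has not been shown for a fully substituted aryne or an α,α-dialkoxy acid. No ring is closed and no stereocentre is created. The regioselectivity needed is attack at C7, and it should be secured by the C5 methoxyl, whose inductive effect makes the remote aryne carbon the electrophilic one and stabilises the developing C6 anion, against the modest steric bias of the C8 prenyl group. The chemoselectivity needed is acyl transfer before protonation, which the dry cesium salt in an aprotic ether solvent favours, while the ketal removes the more electrophilic ketone (otherwise open to attack through a five-membered transition structure) and the MOM ether cannot be cleaved by fluoride to a competing phenoxide. An excess of carboxylate keeps the hindered product phenoxide from adding to a second aryne.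

Step 11
Reactants: 24 1-[7-hydroxy-5-methoxy-2,2-dimethyl-8-(3-methylbut-2-en-1-yl)-2H-chromen-6-yl]-2,2-dimethoxy-2-[4-(methoxymethoxy)phenyl]ethan-1-one
Product: 25 derrisdione A
Conditions: 3 M aq. HCl, THF, 45 °C
Reagents that add atoms: water, O
Why: Specific-acid-catalysed hydrolysis should ionise the dimethyl ketal to an aryl-stabilised oxocarbenium ion and cleave the aryl MOM acetal in the same pot, while the C7 hydroxyl is held in a hydrogen bond to the C6 ketone and is a poor nucleophile towards the prenyl group, and the alcohol-free aqueous medium drives any cyclic mixed ketal back to the open diketone.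

**Compound list**

1 | 5-methoxyresorcinol (5-methoxybenzene-1,3-diol) | COc1cc(O)cc(O)c1 | starting material
2 | 1-methoxy-3,5-bis(methoxymethoxy)benzene | COCOc1cc(OC)cc(OCOC)c1 | intermediate
3 | prenyl bromide (1-bromo-3-methylbut-2-ene) | CC(C)=CCBr | starting material
4 | [4-methoxy-2,6-bis(methoxymethoxy)phenyl]lithium | [Li]c1c(OCOC)cc(OC)cc1OCOC | intermediate
5 | 5-methoxy-1,3-bis(methoxymethoxy)-2-(3-methylbut-2-en-1-yl)benzene | COCOc1cc(OC)cc(OCOC)c1CC=C(C)C | intermediate
6 | 2-bromo-1-methoxy-3,5-bis(methoxymethoxy)-4-(3-methylbut-2-en-1-yl)benzene | COCOc1cc(OC)c(Br)c(OCOC)c1CC=C(C)C | intermediate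
7 | 4-bromo-5-methoxy-2-(3-methylbut-2-en-1-yl)benzene-1,3-diol | COc1cc(O)c(CC=C(C)C)c(O)c1Br | intermediate
8 | 3-methylbut-2-enal | CC(C)=CC=O | starting material
9 | 4-bromo-3-hydroxy-5-methoxy-6-(3-methylbut-2-en-1-ylidene)-2-(3-methylbut-2-en-1-yl)cyclohexa-2,4-dien-1-one | O=C1C(CC=C(C)C)=C(O)C(Br)=C(OC)C1=CC=C(C)C | intermediate
10 | 6-bromo-5-methoxy-2,2-dimethyl-8-(3-methylbut-2-en-1-yl)-2H-chromen-7-ol | COc1c(Br)c(O)c(CC=C(C)C)c2OC(C)(C)C=Cc12 | intermediate
11 | {[6-bromo-5-methoxy-2,2-dimethyl-8-(3-methylbut-2-en-1-yl)-2H-chromen-7-yl]oxy}trimethylsilane | COc1c(Br)c(O[Si](C)(C)C)c(CC=C(C)C)c2OC(C)(C)C=Cc12 | intermediate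
12 | {5-methoxy-2,2-dimethyl-8-(3-methylbut-2-en-1-yl)-7-[(trimethylsilyl)oxy]-2H-chromen-6-yl}lithium | COc1c([Li])c(O[Si](C)(C)C)c(CC=C(C)C)c2OC(C)(C)C=Cc12 | intermediate
13 | lithium 5-methoxy-2,2-dimethyl-8-(3-methylbut-2-en-1-yl)-6-(trimethylsilyl)-2H-chromen-7-olate | COc1c([Si](C)(C)C)c([O-])c(CC=C(C)C)c2OC(C)(C)C=Cc12.[Li+] | intermediate
14 | 5-methoxy-2,2-dimethyl-8-(3-methylbut-2-en-1-yl)-6-(trimethylsilyl)-2H-chromen-7-yl trifluoromethanesulfonate | COc1c([Si](C)(C)C)c(OS(=O)(=O)C(F)(F)F)c(CC=C(C)C)c2OC(C)(C)C=Cc12 | intermediate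
15 | 4-hydroxyphenylglyoxylic acid [2-(4-hydroxyphenyl)-2-oxoacetic acid] | O=C(O)C(=O)c1ccc(O)cc1 | starting material
16 | methyl 2-(4-hydroxyphenyl)-2,2-dimethoxyacetate | COC(=O)C(OC)(OC)c1ccc(O)cc1 | intermediate
17 | methyl 2,2-dimethoxy-2-[4-(methoxymethoxy)phenyl]acetate | COCOc1ccc(cc1)C(OC)(OC)C(=O)OC | intermediate
18 | sodium 2,2-dimethoxy-2-[4-(methoxymethoxy)phenyl]acetate | COCOc1ccc(cc1)C(OC)(OC)C(=O)[O-].[Na+] | intermediate
19 | 2,2-dimethoxy-2-[4-(methoxymethoxy)phenyl]acetic acid | COCOc1ccc(cc1)C(OC)(OC)C(=O)O | intermediate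
20 | cesium 2,2-dimethoxy-2-[4-(methoxymethoxy)phenyl]acetate | COCOc1ccc(cc1)C(OC)(OC)C(=O)[O-].[Cs+] | intermediate
21 | 6,7-didehydro-5-methoxy-2,2-dimethyl-8-(3-methylbut-2-en-1-yl)-2H-chromene (aryne) | COC1=C2C=CC(C)(C)OC2=C(CC=C(C)C)C#C1 | intermediate
22 | cesium 7-{2,2-dimethoxy-2-[4-(methoxymethoxy)phenyl]acetoxy}-5-methoxy-2,2-dimethyl-8-(3-methylbut-2-en-1-yl)-2H-chromen-6-ide | COc1[c-]c(OC(=O)C(OC)(OC)c3ccc(OCOC)cc3)c(CC=C(C)C)c2OC(C)(C)C=Cc12.[Cs+] | intermediate
23 | cesium 6-{2,2-dimethoxy-2-[4-(methoxymethoxy)phenyl]acetyl}-5-methoxy-2,2-dimethyl-8-(3-methylbut-2-en-1-yl)-2H-chromen-7-olate | COc1c(C(=O)C(OC)(OC)c3ccc(OCOC)cc3)c([O-])c(CC=C(C)C)c2OC(C)(C)C=Cc12.[Cs+] | intermediate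
24 | 1-[7-hydroxy-5-methoxy-2,2-dimethyl-8-(3-methylbut-2-en-1-yl)-2H-chromen-6-yl]-2,2-dimethoxy-2-[4-(methoxymethoxy)phenyl]ethan-1-one (O-methoxymethyl derrisdione A dimethyl ketal) | COc1c(C(=O)C(OC)(OC)c3ccc(OCOC)cc3)c(O)c(CC=C(C)C)c2OC(C)(C)C=Cc12 | intermediate
25 | derrisdione A, 1-[7-hydroxy-5-methoxy-2,2-dimethyl-8-(3-methylbut-2-en-1-yl)-2H-chromen-6-yl]-2-(4-hydroxyphenyl)ethane-1,2-dione | COc1c2c(c(CC=C(C)C)c(O)c1C(=O)C(=O)c1ccc(O)cc1)OC(C)(C)C=C2 | target

**Step count**

Total steps: 11. Longest linear sequence: 8 steps (steps 1 to 6, then 10 and 11, from 1); the acid branch (steps 7 to 9) joins at step 10.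

**Steps most likely to fail**

Step 10. The C6 aryl anion may be protonated before it captures the acyl carbon, leaving an aryl ester. The carboxylate may also add at C6 instead of C7 because the C8 prenyl group shields C7, or the hindered acyl group may transfer too slowly. The fallback uses known chemistry and sets out from 10 and 19. Steglich esterification (EDC·HCl, DMAP, CH2Cl2) should give 6-bromo-5-methoxy-2,2-dimethyl-8-(3-methylbut-2-en-1-yl)-2H-chromen-7-yl 2,2-dimethoxy-2-[4-(methoxymethoxy)phenyl]acetate F1. Treatment with t-BuLi (2 equiv, THF, −100 °C to −78 °C) exchanges bromine for lithium, and the C6 aryllithium undergoes the anionic ortho-Fries acyl shift. Aqueous NH4Cl then returns the route to 24, with the regiochemistry fixed by the position of the bromine.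

Step 11. During the acid treatment the C7 hydroxyl may add to the protonated prenyl double bond (closure to a dihydropyran), or it may trap the oxocarbenium ion of the ketal to give a cyclic mixed ketal that is slow to reopen. The fallback replaces the acid-labile phenol protecting group by one removed under neutral conditions and sets out from 16. O-Allylation (allyl bromide, K2CO3, acetone) gives methyl 2,2-dimethoxy-2-[4-(prop-2-en-1-yloxy)phenyl]acetate F2. Saponification as in step 9 gives 2,2-dimethoxy-2-[4-(prop-2-en-1-yloxy)phenyl]acetic acid F3. Insertion into the aryne from 14 under the conditions of step 10 gives 1-[7-hydroxy-5-methoxy-2,2-dimethyl-8-(3-methylbut-2-en-1-yl)-2H-chromen-6-yl]-2,2-dimethoxy-2-[4-(prop-2-en-1-yloxy)phenyl]ethan-1-one F4. Allyl transfer to morpholine with Pd(PPh3)4 (a zerovalent palladium complex, THF, rt) gives 1-[7-hydroxy-5-methoxy-2,2-dimethyl-8-(3-methylbut-2-en-1-yl)-2H-chromen-6-yl]-2-(4-hydroxyphenyl)-2,2-dimethoxyethan-1-one F5. The ketal alone is then hydrolysed under much milder acid (PPTS, acetone/H2O, rt), and the route is rejoined at 25.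

Step 5. Condensation at the hindered ring carbon of the brominated diol may be slow, so that self-condensation of the enal takes over. The fallback builds the pyran ring by a Claisen route before bromine is introduced and sets out from 5. MOM cleavage (HCl, MeOH, 40 °C) gives 5-methoxy-2-(3-methylbut-2-en-1-yl)benzene-1,3-diol F6. Mono-O-alkylation with 3-chloro-3-methylbut-1-yne (DBU, CuCl2 cat., MeCN, 0 °C) gives 5-methoxy-3-[(2-methylbut-3-yn-2-yl)oxy]-2-(3-methylbut-2-en-1-yl)phenol F7. Heating (xylene, 140 °C) brings about aromatic propargyl Claisen rearrangement, 1,5-hydrogen shift and oxa-6π closure at the only free ortho position, to give 5-methoxy-2,2-dimethyl-8-(3-methylbut-2-en-1-yl)-2H-chromen-7-ol F8. Ortho-bromination of the phenol at C6, the only open ring position (NBS, iPr2NH cat., CH2Cl2, −78 °C), returns the route to 10.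

**Further compounds**

F1 | step 10 | 6-bromo-5-methoxy-2,2-dimethyl-8-(3-methylbut-2-en-1-yl)-2H-chromen-7-yl 2,2-dimethoxy-2-[4-(methoxymethoxy)phenyl]acetate | COc1c(Br)c(OC(=O)C(OC)(OC)c3ccc(OCOC)cc3)c(CC=C(C)C)c2OC(C)(C)C=Cc12
F2 | step 11 | methyl 2,2-dimethoxy-2-[4-(prop-2-en-1-yloxy)phenyl]acetate | C=CCOc1ccc(cc1)C(OC)(OC)C(=O)OC
F3 | step 11 | 2,2-dimethoxy-2-[4-(prop-2-en-1-yloxy)phenyl]acetic acid | C=CCOc1ccc(cc1)C(OC)(OC)C(=O)O
F4 | step 11 | 1-[7-hydroxy-5-methoxy-2,2-dimethyl-8-(3-methylbut-2-en-1-yl)-2H-chromen-6-yl]-2,2-dimethoxy-2-[4-(prop-2-en-1-yloxy)phenyl]ethan-1-one | COc1c(C(=O)C(OC)(OC)c3ccc(OCC=C)cc3)c(O)c(CC=C(C)C)c2OC(C)(C)C=Cc12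
F5 | step 11 | 1-[7-hydroxy-5-methoxy-2,2-dimethyl-8-(3-methylbut-2-en-1-yl)-2H-chromen-6-yl]-2-(4-hydroxyphenyl)-2,2-dimethoxyethan-1-one | COc1c(C(=O)C(OC)(OC)c3ccc(O)cc3)c(O)c(CC=C(C)C)c2OC(C)(C)C=Cc12
F6 | step 5 | 5-methoxy-2-(3-methylbut-2-en-1-yl)benzene-1,3-diol | COc1cc(O)c(CC=C(C)C)c(O)c1
F7 | step 5 | 5-methoxy-3-[(2-methylbut-3-yn-2-yl)oxy]-2-(3-methylbut-2-en-1-yl)phenol | COc1cc(O)c(CC=C(C)C)c(OC(C)(C)C#C)c1
F8 | step 5 | 5-methoxy-2,2-dimethyl-8-(3-methylbut-2-en-1-yl)-2H-chromen-7-ol | COc1cc(O)c(CC=C(C)C)c2OC(C)(C)C=Cc12
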